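## Retrosynthetic overview

1. The route rests on the α-ketol of the six-membered ring, C1(=O)–C6(OH). Exchanging its carbonyl and carbinol carbons gives a 1-acylcyclopent-3-en-1-ol whose five-membered ring has a mirror plane, so the cyclohexenone can be made by moving one ring CH2 (new bond C5–C6).
2. Endgame: C2=C3 and the C4 hydroxyl come from a 3,4-epoxide by β-elimination. The epoxide comes from the C3=C4 alkene left by the shift and is placed cis to the C6 hydroxyl by that hydroxyl.
3. The acylcyclopentenol comes from a boron aldol (bond C1'–C2', sets C2') between O-silylated 1-acetylcyclopent-3-en-1-ol and (9Z)-hexadec-9-enal from palmitoleic acid. The C2' oxygen is carried as a TBS ether through the shift.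
4. 1-Acetylcyclopent-3-en-1-ol comes from methyl 2,2-dimethoxypropanoate by double allyl Grignard addition, ring-closing metathesis and ketal hydrolysis.
5. Ring order: the cyclopentene is closed first (metathesis), then the six-membered ring is made from it by ring enlargement; no other ring is formed.

Key step: step 9

Remark: atoms carry the locants of the target throughout (in the acyclic ketols the ring carbinol carbon is C1, the acyl carbon C6, the chain C1', C2' and so on); the CIP descriptor of C6 reads S in 16–18 and R in 19 only because the ranking of C5 and C1' changes, no bond at C6 being touched after step 9.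

## Route

Step 1
Reactants: 1 methyl 2,2-dimethoxypropanoate; 2 allylmagnesium bromide (2.3 equiv, solution in Et2O)
Product: 4 4-(1,1-dimethoxyethyl)hepta-1,6-dien-4-ol, via 2,2-dimethoxyhex-5-en-3-one 3 (not isolated)
Conditions: Et2O/THF, −78 → 0 °C; aq. NH4Cl
Reagents that add atoms: none
Why: Double Grignard addition to an ester, in which the first allyl group gives ketone 3 after loss of methoxide and 3, more electrophilic than 1, takes up the second allyl group at once, while the dimethyl ketal keeps the future acetyl carbonyl masked; no stereocentre is formed.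

Step 2
Reactants: 4 4-(1,1-dimethoxyethyl)hepta-1,6-dien-4-ol
Product: 5 1-(1,1-dimethoxyethyl)cyclopent-3-en-1-ol
Conditions: RuCl2(=CHPh)(PCy3)(H2IMes) (second-generation Grubbs catalyst, 1 mol %), CH2Cl2, 40 °C
Reagents that add atoms: none
Why: Ring-closing metathesis of a 4,4-disubstituted hepta-1,6-diene, a closure favoured by the geminal substitution and tolerant of the free tertiary hydroxyl and the ketal; ethene leaves and the ring keeps its mirror plane.

Step 3
Reactants: 5 1-(1,1-dimethoxyethyl)cyclopent-3-en-1-ol
Product: 6 1-(1-hydroxycyclopent-3-en-1-yl)ethan-1-one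
Conditions: 1 M HCl, THF, 20 °C
Reagents that add atoms: water, O
Why: Acid-catalysed ketal hydrolysis at room temperature, mild enough that the tertiary homoallylic alcohol should neither eliminate nor undergo an acid-induced ketol shift; no stereocentre is formed.

Step 4
Reactants: 6 1-(1-hydroxycyclopent-3-en-1-yl)ethan-1-one
Product: 7 1-[1-(trimethylsilyloxy)cyclopent-3-en-1-yl]ethan-1-one
Conditions: 1-(trimethylsilyl)imidazole, CH2Cl2, 20 °C
Reagents that add atoms: 1-(trimethylsilyl)imidazole, C[Si](C)(C)n1ccnc1
Why: Silylation of a hindered tertiary alcohol with an N-silylimidazole, which does not enolise the methyl ketone; α-trimethylsilyloxy ketones of this kind are established aldol donors and the silyl group keeps the hydroxyl off boron in step 7.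

Step 5
Reactants: 8 palmitoleic acid
Product: 9 (9Z)-hexadec-9-en-1-ol
Conditions: LiAlH4, THF, 0 → 20 °C; then H2O, aq. NaOH
Reagents that add atoms: none
Why: Hydride reduction of a carboxylic acid to the primary alcohol with LiAlH4, which leaves the isolated Z-alkene untouched.

Step 6
Reactants: 9 (9Z)-hexadec-9-en-1-ol
Product: 10 (9Z)-hexadec-9-enal
Conditions: TEMPO (10 mol %), PhI(OAc)2, CH2Cl2, 20 °C
Reagents that add atoms: none
Why: Nitroxyl-catalysed oxidation of a primary alcohol, which stops at the aldehyde and neither attacks nor isomerises the Z-alkene; the aldehyde carbon is the future C2'.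

Step 7
Reactants: 7 1-[1-(trimethylsilyloxy)cyclopent-3-en-1-yl]ethan-1-one; 10 (9Z)-hexadec-9-enal
Product: 14 (3S,11Z)-3-hydroxy-1-(1-hydroxycyclopent-3-en-1-yl)octadec-11-en-1-one, via boron enolate 11 (not isolated), via boron aldolate 12 (not isolated), via trimethylsilyl ether 13 (not isolated)
Conditions: (−)-Ipc2BCl, Et3N, Et2O, 0 °C; 10, −78 → −20 °C; H2O2, MeOH, pH 7 buffer, 0 °C; then citric acid, MeOH, 20 °C
Reagents that add atoms: none
Why: Reagent-controlled boron aldol of a methyl ketone, in which (−)-Ipc2BCl and Et3N form enolate 11 on the only enolisable side and the isopinocampheyl groups are expected to steer 11 to the re face of aldehyde 10 in a cyclic boron-bound transition state (the sense assigned to methyl ketone enolates of this reagent), which sets the carbinol carbon (C2' of the target) as S; oxidative work-up frees 13 from boron, mild acid removes the tertiary trimethylsilyl group, and the enantiomeric purity is to be measured on 14.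

Step 8
Reactants: 14 (3S,11Z)-3-hydroxy-1-(1-hydroxycyclopent-3-en-1-yl)octadec-11-en-1-one
Product: 15 (3S,11Z)-3-[(tert-butyldimethylsilyl)oxy]-1-(1-hydroxycyclopent-3-en-1-yl)octadec-11-en-1-one
Conditions: TBSCl, imidazole, DMF, 0 → 20 °C
Reagents that add atoms: tert-butyldimethylsilyl chloride, CC(C)(C)[Si](C)(C)Cl
Why: Silyl ether formation with the chloride and imidazole is far faster at the secondary than at the hindered tertiary α-keto hydroxyl, so only O2' is protected; the stereocentre is untouched, and the β-silyloxy group later blocks retro-aldol cleavage and serves as the control element of step 9.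

Step 9
Reactants: 15 (3S,11Z)-3-[(tert-butyldimethylsilyl)oxy]-1-(1-hydroxycyclopent-3-en-1-yl)octadec-11-en-1-one
Product: 16 (6S)-6-{(2S,10Z)-2-[(tert-butyldimethylsilyl)oxy]heptadec-10-en-1-yl}-6-hydroxycyclohex-3-en-1-one
Conditions: Zn(OTf)2 (0.3 equiv), 2,6-di-tert-butyl-4-methylpyridine (0.3 equiv), 4 Å molecular sieves, ClCH2CH2Cl, 20 → 45 °C, stopped at full conversion
Reagents that add atoms: none
Why: The zinc ion binds the tertiary hydroxyl and the ketone oxygen of 15 in a five-membered chelate that holds O–C1–C6=O syn-periplanar, activates the acyl carbon C6 and places the two ring CH2 groups above and below the chelate plane; the ring C–C bond aligned with the carbonyl π* then shifts suprafacially from C1 to C6 while C1–O becomes the new carbonyl and the proton passes to the new alkoxide (α-ketol or acyloin rearrangement, the reaction type known from the Lewis-acid ring enlargement of 1-acylcyclopentanols to 2-alkyl-2-hydroxycyclohexanones and from the D-homoannulation of 17-hydroxy-20-keto steroids). The six-membered ring is thus made by a 1,2-shift that inserts C6 into the five-membered ring (bond C5–C6 forms as C1–C5 breaks), not by an exo or endo cyclisation, and the change from cyclopentene to cyclohexene pulls the equilibrium forward. Because the cyclopentene is symmetric either CH2 gives the same constitution, with the alkene at C3=C4, β,γ to the ketone; which CH2 migrates decides C6, the only new stereocentre. C6 is controlled by the C2' silyloxy centre through open-chain 1,3-induction (the polar model for β-alkoxy carbonyl compounds): with the metal on the side away from the chain, the C1'–C2' bond stands perpendicular to the carbonyl and anti to the incoming carbon, the C–OSi dipole opposes C=O and the long chain points outward, so for (2'S) the si face of the C6 carbonyl is covered and the ring CH2 is delivered to the re face, giving the 1,3-anti relation of the C2' and C6 oxygens that the target has. The step needs this face selectivity, no drift of C3=C4 into conjugation and no loss of the β-silyloxy group; the silyl ether (a free β-hydroxyl could undergo retro-aldol cleavage and cannot share one metal with the ketol chelate), the hindered pyridine that takes up traces of triflic acid and the lowest workable temperature serve these ends.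

Step 10
Reactants: 16 (6S)-6-{(2S,10Z)-2-[(tert-butyldimethylsilyl)oxy]heptadec-10-en-1-yl}-6-hydroxycyclohex-3-en-1-one
Product: 17 (1R,4S,6S)-4-{(2S,10Z)-2-[(tert-butyldimethylsilyl)oxy]heptadec-10-en-1-yl}-4-hydroxy-7-oxabicyclo[4.1.0]heptan-3-one (epoxide cis to the tertiary hydroxyl)
Conditions: VO(acac)2 (5 mol %), t-BuOOH (decane solution), CH2Cl2, 0 → 20 °C; aq. Na2S2O3
Reagents that add atoms: tert-butyl hydroperoxide, CC(C)(C)OO
Why: Hydroxyl-directed epoxidation, in which the C6 alkoxide binds vanadium and delivers the peroxide oxygen to the homoallylic C3=C4 bond on its own face, so the two new stereocentres C3 and C4 carry the epoxide cis to the C6 hydroxyl, while the distant Z-alkene, with no free hydroxyl in reach, should be left alone.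

Step 11
Reactants: 17 (1R,4S,6S)-4-{(2S,10Z)-2-[(tert-butyldimethylsilyl)oxy]heptadec-10-en-1-yl}-4-hydroxy-7-oxabicyclo[4.1.0]heptan-3-one
Product: 18 (4S,6S)-6-{(2S,10Z)-2-[(tert-butyldimethylsilyl)oxy]heptadec-10-en-1-yl}-4,6-dihydroxycyclohex-2-en-1-one
Conditions: Et3N, CH2Cl2, 0 → 20 °C
Reagents that add atoms: none
Why: Base-induced β-elimination (E1cB) of a β,γ-epoxy ketone, in which Et3N removes a C2 proton and the enolate opens the epoxide at C3; the C4–O bond is never broken, so the C4 hydroxyl keeps the configuration set in step 10, cis to the C6 hydroxyl.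

Step 12
Reactants: 18 (4S,6S)-6-{(2S,10Z)-2-[(tert-butyldimethylsilyl)oxy]heptadec-10-en-1-yl}-4,6-dihydroxycyclohex-2-en-1-one
Product: 19 (4S,6R)-4,6-dihydroxy-6-[(2S,10Z)-2-hydroxyheptadec-10-en-1-yl]cyclohex-2-en-1-one
Conditions: HF·pyridine, pyridine, THF, 0 → 20 °C
Reagents that add atoms: none
Why: Fluoride-induced cleavage of the secondary silyl ether under buffered conditions, in which the γ-hydroxy enone and the tertiary α-ketol should neither dehydrate nor rearrange; no stereocentre is touched.

## Compound list

1 | methyl 2,2-dimethoxypropanoate | COC(=O)C(C)(OC)OC | starting material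
2 | allylmagnesium bromide (prop-2-en-1-ylmagnesium bromide) | C=CC[Mg]Br | starting material
3 | 2,2-dimethoxyhex-5-en-3-one | C=CCC(=O)C(C)(OC)OC | intermediate (not isolated)
4 | 4-(1,1-dimethoxyethyl)hepta-1,6-dien-4-ol | C=CCC(O)(CC=C)C(C)(OC)OC | intermediate
5 | 1-(1,1-dimethoxyethyl)cyclopent-3-en-1-ol | COC(C)(OC)C1(O)CC=CC1 | intermediate
6 | 1-(1-hydroxycyclopent-3-en-1-yl)ethan-1-one | CC(=O)C1(O)CC=CC1 | intermediate
7 | 1-[1-(trimethylsilyloxy)cyclopent-3-en-1-yl]ethan-1-one | CC(=O)C1(O[Si](C)(C)C)CC=CC1 | intermediate
8 | palmitoleic acid, (9Z)-hexadec-9-enoic acid | CCCCCC/C=C\CCCCCCCC(=O)O | starting material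
9 | (9Z)-hexadec-9-en-1-ol | CCCCCC/C=C\CCCCCCCCO | intermediate
10 | (9Z)-hexadec-9-enal | CCCCCC/C=C\CCCCCCCC=O | intermediate
11 | diisopinocampheyl{1-[1-(trimethylsilyloxy)cyclopent-3-en-1-yl]ethenyloxy}borane, isopinocampheyl groups as in (−)-Ipc2BCl | C=C(OB([C@@H]1C[C@@H]2C[C@H]([C@H]1C)C2(C)C)[C@@H]1C[C@@H]2C[C@H]([C@H]1C)C2(C)C)C1(O[Si](C)(C)C)CC=CC1 | intermediate (not isolated)
12 | O-diisopinocampheylboryl derivative of 13 (boron aldolate, 3S) | CCCCCC/C=C\CCCCCCC[C@H](OB([C@@H]1C[C@@H]2C[C@H]([C@H]1C)C2(C)C)[C@@H]1C[C@@H]2C[C@H]([C@H]1C)C2(C)C)CC(=O)C1(O[Si](C)(C)C)CC=CC1 | intermediate (not isolated)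
13 | (3S,11Z)-3-hydroxy-1-[1-(trimethylsilyloxy)cyclopent-3-en-1-yl]octadec-11-en-1-one | CCCCCC/C=C\CCCCCCC[C@H](O)CC(=O)C1(O[Si](C)(C)C)CC=CC1 | intermediate (not isolated)
14 | (3S,11Z)-3-hydroxy-1-(1-hydroxycyclopent-3-en-1-yl)octadec-11-en-1-one | CCCCCC/C=C\CCCCCCC[C@H](O)CC(=O)C1(O)CC=CC1 | intermediate
15 | (3S,11Z)-3-[(tert-butyldimethylsilyl)oxy]-1-(1-hydroxycyclopent-3-en-1-yl)octadec-11-en-1-one | CCCCCC/C=C\CCCCCCC[C@H](O[Si](C)(C)C(C)(C)C)CC(=O)C1(O)CC=CC1 | intermediate
16 | (6S)-6-{(2S,10Z)-2-[(tert-butyldimethylsilyl)oxy]heptadec-10-en-1-yl}-6-hydroxycyclohex-3-en-1-one | CCCCCC/C=C\CCCCCCC[C@H](O[Si](C)(C)C(C)(C)C)C[C@@]1(O)CC=CCC1=O | intermediate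
17 | (1R,4S,6S)-4-{(2S,10Z)-2-[(tert-butyldimethylsilyl)oxy]heptadec-10-en-1-yl}-4-hydroxy-7-oxabicyclo[4.1.0]heptan-3-one | CCCCCC/C=C\CCCCCCC[C@H](O[Si](C)(C)C(C)(C)C)C[C@@]1(O)C[C@@H]2O[C@@H]2CC1=O | intermediate
18 | (4S,6S)-6-{(2S,10Z)-2-[(tert-butyldimethylsilyl)oxy]heptadec-10-en-1-yl}-4,6-dihydroxycyclohex-2-en-1-one | CCCCCC/C=C\CCCCCCC[C@H](O[Si](C)(C)C(C)(C)C)C[C@@]1(O)C[C@H](O)C=CC1=O | intermediate
19 | (4S,6R)-4,6-dihydroxy-6-[(2S,10Z)-2-hydroxyheptadec-10-en-1-yl]cyclohex-2-en-1-one | CCCCCC/C=C\CCCCCCC[C@H](O)C[C@@]1(O)C[C@H](O)C=CC1=O | target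

## Step count and risks

Total step count: 12. Longest linear sequence: 10 steps (steps 1–4 and 7–12, from methyl 2,2-dimethoxypropanoate); the aldehyde branch (steps 5 and 6) joins at step 7.

Steps most likely to fail:

1. Step 9. The open-chain 1,3-induction may be too weak, so that both ring CH2 groups migrate and the C6 epimer accompanies 16. Long exposure to the Lewis acid could add a second 1,2-shift (C1' from C6 to C1) that exchanges the two C6 configurations. Conjugation of C3=C4 is a further risk and is dealt with under step 10. A chiral bis(oxazoline) ligand on Cu(OTf)2 in place of Zn(OTf)2 would be tried first, but that is a change of conditions only. Fallback, from 14 back to 19: no induction is asked of the shift. The unprotected diol 14 is rearranged with Zn(OTf)2 as in step 9. The product is a pair of C6-epimeric 1,3-diols, which differ as anti and syn diols and should separate on silica. (6S)-6-hydroxy-6-[(2S,10Z)-2-hydroxyheptadec-10-en-1-yl]cyclohex-3-en-1-one F1 is kept and its epimer (6R)-6-hydroxy-6-[(2S,10Z)-2-hydroxyheptadec-10-en-1-yl]cyclohex-3-en-1-one F2 is set aside. F1 is epoxidised without protection (VO(acac)2, t-BuOOH; the C6 hydroxyl is the one nearest to C3=C4) to the epoxy diol (1R,4R,6S)-4-hydroxy-4-[(2S,10Z)-2-hydroxyheptadec-10-en-1-yl]-7-oxabicyclo[4.1.0]heptan-3-one F3, and Et3N opens F3 to 19. Up to half of the material would be lost, but the sequence is two steps shorter and needs no selectivity in the shift.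

2. Step 7. The boron enolate may discriminate the two faces of the aldehyde incompletely, methyl ketone enolates being the less selective substrates of this reagent. Because step 9 is controlled by C2', the minor enantiomer would be carried through to the enantiomer of 19. Fallback, from 14 of insufficient enantiomeric purity back to 14: C2' is erased and set again under catalyst control. MsCl and Et3N convert 14 through the mesylate 1-(1-hydroxycyclopent-3-en-1-yl)-1-oxooctadec-11-en-3-yl methanesulfonate F4, which eliminates in the flask, into the α'-hydroxy enone (2E,11Z)-1-(1-hydroxycyclopent-3-en-1-yl)octadeca-2,11-dien-1-one F5. Copper-catalysed enantioselective conjugate borylation (CuCl, NaOt-Bu, a Josiphos-type diphosphine, B2pin2, MeOH, THF) then gives the boronate (3S,11Z)-1-(1-hydroxycyclopent-3-en-1-yl)-3-(4,4,5,5-tetramethyl-1,3,2-dioxaborolan-2-yl)octadec-11-en-1-one F6. The ligand enantiomer is chosen as the one that leads to the 3S product, assigned after oxidation of a sample. NaBO3·4H2O in THF/H2O oxidises the C–B bond with retention and returns 14.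

3. Step 10. The β,γ-unsaturated ketone 16 may slip into conjugation (C2=C3) before oxygen is delivered, or the tertiary α-keto alkoxide may bind vanadium too weakly for clean facial control. Fallback, from 15 back to 17: the order is inverted so that no β,γ-unsaturated ketone is ever formed. VO(acac)2 and t-BuOOH epoxidise the cyclopentene of 15 under direction of its tertiary hydroxyl to the cis-epoxy ketol (3S,11Z)-3-[(tert-butyldimethylsilyl)oxy]-1-[(1R,3r,5S)-3-hydroxy-6-oxabicyclo[3.1.0]hexan-3-yl]octadec-11-en-1-one F7 (epoxide cis to the hydroxyl), whose ring keeps its mirror plane. The Zn(OTf)2-mediated shift of step 9 applied to F7 should then give 17 directly. Both oxygen atoms of the chelate stay on the same side of the migrating ring, so the epoxide that was cis to the old hydroxyl is cis to the new one. The epoxide has to survive the Lewis acid, which is why this order is the fallback and not the first choice.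

## Further compounds

F1 | step 9 | (6S)-6-hydroxy-6-[(2S,10Z)-2-hydroxyheptadec-10-en-1-yl]cyclohex-3-en-1-one | CCCCCC/C=C\CCCCCCC[C@H](O)C[C@@]1(O)CC=CCC1=O
F2 | step 9 | (6R)-6-hydroxy-6-[(2S,10Z)-2-hydroxyheptadec-10-en-1-yl]cyclohex-3-en-1-one | CCCCCC/C=C\CCCCCCC[C@H](O)C[C@]1(O)CC=CCC1=O
F3 | step 9 | (1R,4R,6S)-4-hydroxy-4-[(2S,10Z)-2-hydroxyheptadec-10-en-1-yl]-7-oxabicyclo[4.1.0]heptan-3-one | CCCCCC/C=C\CCCCCCC[C@H](O)C[C@@]1(O)C[C@@H]2O[C@@H]2CC1=O
F4 | step 7 | 1-(1-hydroxycyclopent-3-en-1-yl)-1-oxooctadec-11-en-3-yl methanesulfonate (11Z; C3 as in the scalemic 14 used) | CCCCCC/C=C\CCCCCCCC(OS(C)(=O)=O)CC(=O)C1(O)CC=CC1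
F5 | step 7 | (2E,11Z)-1-(1-hydroxycyclopent-3-en-1-yl)octadeca-2,11-dien-1-one | CCCCCC/C=C\CCCCCCC/C=C/C(=O)C1(O)CC=CC1
F6 | step 7 | (3S,11Z)-1-(1-hydroxycyclopent-3-en-1-yl)-3-(4,4,5,5-tetramethyl-1,3,2-dioxaborolan-2-yl)octadec-11-en-1-one | CCCCCC/C=C\CCCCCCC[C@H](B1OC(C)(C)C(C)(C)O1)CC(=O)C1(O)CC=CC1
F7 | step 10 | (3S,11Z)-3-[(tert-butyldimethylsilyl)oxy]-1-[(1R,3r,5S)-3-hydroxy-6-oxabicyclo[3.1.0]hexan-3-yl]octadec-11-en-1-one | CCCCCC/C=C\CCCCCCC[C@H](O[Si](C)(C)C(C)(C)C)CC(=O)[C@]1(O)C[C@H]2O[C@H]2C1
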